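**Retrosynthetic overview**

- The strategy rests on the C2=C3 double bond of the furan ring (O1–C2–C3–C3a–C7a) of the benzofuran. It joins C2 (bonded to O1 and the 4-hydroxy-3-methoxyphenyl ring) to C3 (bonded to C3a and the formyl carbon), and both atoms are carbonyl carbons in the precursor.
- Target ⇒ (acetate methanolysis, O-debenzylation, CH3 → CHO oxidation) the 2-aryl-3-methylbenzofuran carrying an O-benzyl and an O-acetyl group.
- C2=C3 ⇒ intramolecular ketone–ester McMurry coupling of an ortho-acetylphenyl O-benzylvanillate. The furan ring is the only ring made; both benzene rings are bought.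
- Ester C–O ⇒ ortho-acetylphenol + O-benzylvanilloyl chloride; aryl–acetyl C–C ⇒ Fries rearrangement of dihydroconiferyl alcohol diacetate.

Key step: step 5

Remark: the target has no stereocentre. The side-chain alcohol is carried as the acetate that the Fries sequence installs, not as a silyl ether; a remote alkyl acetate is expected to tolerate low-valent titanium, DDQ and BCl3, and this saves two protecting-group operations.

**Step 1**
Reactants: 1 dihydroconiferyl alcohol [4-(3-hydroxypropyl)-2-methoxyphenol]
Product: 2 3-(4-acetoxy-3-methoxyphenyl)propyl acetate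
Conditions: Ac2O, pyridine, DMAP (cat.), CH2Cl2, 0 °C to rt
Reagents that add atoms: acetic anhydride, CC(=O)OC(C)=O
Why: DMAP-catalysed O-acetylation (nucleophilic acyl substitution) esterifies both the phenol and the primary alcohol, which gives the aryl acetate needed for the Fries rearrangement and protects the side chain in the same operation.

**Step 2**
Reactants: 2 3-(4-acetoxy-3-methoxyphenyl)propyl acetate
Product: 4 3-(3-acetyl-4-hydroxy-5-methoxyphenyl)propyl acetate, via difluoroboron chelate 3 (not isolated)
Conditions: BF3·OEt2, AcOH, 90 °C; then H2O, rt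
Reagents that add atoms: none
Why: Fries rearrangement, in which BF3 ionises the aryl acetate and the acyl group is delivered to C6, the only free position ortho to the phenol oxygen (C2 carries OMe, C4 the side chain), where the product should be held as its six-membered difluoroboron chelate until aqueous work-up; BF3 spares the aryl methyl ether and the acetic acid medium makes acyl exchange at the side-chain acetate degenerate.

**Step 3**
Reactants: 5 4-(benzyloxy)-3-methoxybenzoic acid
Product: 6 4-(benzyloxy)-3-methoxybenzoyl chloride
Conditions: (COCl)2, DMF (cat.), CH2Cl2, 0 °C to rt; concentrate and use crude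
Reagents that add atoms: oxalyl chloride, O=C(Cl)C(=O)Cl
Why: Acid chloride formation through the chloroiminium ion generated from DMF and oxalyl chloride (Vilsmeier-type activation), to which the benzyl and methyl ethers are inert and whose by-products are gases.

**Step 4**
Reactants: 4 3-(3-acetyl-4-hydroxy-5-methoxyphenyl)propyl acetate; 6 4-(benzyloxy)-3-methoxybenzoyl chloride
Product: 7 2-acetyl-4-(3-acetoxypropyl)-6-methoxyphenyl 4-(benzyloxy)-3-methoxybenzoate
Conditions: Et3N, DMAP (cat.), CH2Cl2, 0 °C to rt
Reagents that add atoms: none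
Why: DMAP-catalysed O-acylation of the hydrogen-bonded, doubly ortho-substituted phenol by the acid chloride; the amine base is too weak to enolise the ketone, so no Baker–Venkataraman acyl shift is expected and the side-chain acetate is untouched.

**Step 5**
Reactants: 7 2-acetyl-4-(3-acetoxypropyl)-6-methoxyphenyl 4-(benzyloxy)-3-methoxybenzoate
Product: 8 3-{2-[4-(benzyloxy)-3-methoxyphenyl]-7-methoxy-3-methyl-1-benzofuran-5-yl}propyl acetate
Conditions: TiCl3 (about 6 equiv), Zn dust (about 12 equiv), THF, reflux, 2 h; then 7 in THF added by syringe pump, reflux; aq. K2CO3, filtration through Celite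
Reagents that add atoms: none
Why: Zn reduces TiCl3 (trivalent titanium) to low-valent titanium, which transfers electrons to the aryl methyl ketone of 7; the titanium-bound ketyl (or its carbon dianion) adds to the carbonyl carbon of the neighbouring aryl ester, and the oxophilic titanium then removes both oxygens to leave the C2=C3 enol-ether double bond, which here is part of the aromatic furan. The closest known reaction type is the titanium-mediated oxo-ester McMurry cyclisation of 2-acylphenyl esters to benzofurans. The furan ring (O1, C2, C3, C3a, C7a) closes in a 5-exo-trig mode, the former ketone carbon attacking the exocyclic ester C=O. No stereocentre is formed. The step needs chemoselectivity for intramolecular ketone–ester coupling over intermolecular pinacol coupling and over attack on the remote alkyl acetate: the ketone is the only carbonyl reduced readily, the aroyl carbon sits five atoms away on the ortho oxygen, and slow addition to excess titanium keeps the ketyl dilute. The benzyl ether, the methyl ethers and the acetate are not expected to be reduced by this reagent.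

**Step 6**
Reactants: 8 3-{2-[4-(benzyloxy)-3-methoxyphenyl]-7-methoxy-3-methyl-1-benzofuran-5-yl}propyl acetate
Product: 10 3-{2-[4-(benzyloxy)-3-methoxyphenyl]-3-formyl-7-methoxy-1-benzofuran-5-yl}propyl acetate, via 3-hydroxymethyl benzofuran 9 (not isolated)
Conditions: DDQ (2.5 equiv), 1,4-dioxane/H2O (10:1), rt
Reagents that add atoms: water, O
Why: DDQ benzylic oxidation, in which hydride abstraction from the 3-methyl group gives a cation delocalised over C2, O1 and the para-benzyloxyphenyl ring, water traps it as alcohol 9, and a second hydride abstraction gives the aldehyde, whose conjugation with O1 (vinylogous ester) should stop further oxidation while the plain benzyl ether, the acetate and the less activated side-chain ArCH2 survive.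

**Step 7**
Reactants: 10 3-{2-[4-(benzyloxy)-3-methoxyphenyl]-3-formyl-7-methoxy-1-benzofuran-5-yl}propyl acetate
Product: 11 3-[3-formyl-2-(4-hydroxy-3-methoxyphenyl)-7-methoxy-1-benzofuran-5-yl]propyl acetate
Conditions: BCl3, pentamethylbenzene, CH2Cl2, −78 °C; then H2O
Reagents that add atoms: none
Why: Lewis-acid debenzylation, in which BCl3 bound to the guaiacyl oxygens cleaves the benzyl–oxygen bond at −78 °C and pentamethylbenzene takes up the benzyl cation by Friedel–Crafts alkylation, so that the aryl methyl ethers, the acetate and the aldehyde (the last at risk under hydrogenolysis) are left alone.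

**Step 8**
Reactants: 11 3-[3-formyl-2-(4-hydroxy-3-methoxyphenyl)-7-methoxy-1-benzofuran-5-yl]propyl acetate
Product: 12 2-(4-hydroxy-3-methoxyphenyl)-5-(3-hydroxypropyl)-7-methoxy-1-benzofuran-3-carbaldehyde (CNP0309415.0)
Conditions: K2CO3, MeOH, rt; then aq. NH4Cl
Reagents that add atoms: none
Why: Base-catalysed transesterification (Zemplén type) removes the primary acetate as methyl acetate; the aldehyde has no α-hydrogen and the phenoxide returns to the phenol on mild acidification, which should give the target.

**Compound list**

1 | dihydroconiferyl alcohol, 4-(3-hydroxypropyl)-2-methoxyphenol | COc1cc(CCCO)ccc1O | starting material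
2 | 3-(4-acetoxy-3-methoxyphenyl)propyl acetate | CC(=O)OCCCc1ccc(OC(C)=O)c(OC)c1 | intermediate
3 | difluoroboron chelate of 4 (boron on the phenolate oxygen, coordinated by the acetyl oxygen) | CC1=[O+][B-](F)(F)Oc2c(OC)cc(CCCOC(C)=O)cc12 | intermediate
4 | 3-(3-acetyl-4-hydroxy-5-methoxyphenyl)propyl acetate | CC(=O)OCCCc1cc(OC)c(O)c(C(C)=O)c1 | intermediate
5 | 4-(benzyloxy)-3-methoxybenzoic acid | COc1cc(C(=O)O)ccc1OCc1ccccc1 | starting material
6 | 4-(benzyloxy)-3-methoxybenzoyl chloride | COc1cc(C(=O)Cl)ccc1OCc1ccccc1 | intermediate
7 | 2-acetyl-4-(3-acetoxypropyl)-6-methoxyphenyl 4-(benzyloxy)-3-methoxybenzoate | CC(=O)OCCCc1cc(OC)c(OC(=O)c2ccc(OCc3ccccc3)c(OC)c2)c(C(C)=O)c1 | intermediate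
8 | 3-{2-[4-(benzyloxy)-3-methoxyphenyl]-7-methoxy-3-methyl-1-benzofuran-5-yl}propyl acetate | Cc1c(-c2ccc(OCc3ccccc3)c(OC)c2)oc2c(OC)cc(CCCOC(C)=O)cc12 | intermediate
9 | 3-{2-[4-(benzyloxy)-3-methoxyphenyl]-3-(hydroxymethyl)-7-methoxy-1-benzofuran-5-yl}propyl acetate | OCc1c(-c2ccc(OCc3ccccc3)c(OC)c2)oc2c(OC)cc(CCCOC(C)=O)cc12 | intermediate
10 | 3-{2-[4-(benzyloxy)-3-methoxyphenyl]-3-formyl-7-methoxy-1-benzofuran-5-yl}propyl acetate | O=Cc1c(-c2ccc(OCc3ccccc3)c(OC)c2)oc2c(OC)cc(CCCOC(C)=O)cc12 | intermediate
11 | 3-[3-formyl-2-(4-hydroxy-3-methoxyphenyl)-7-methoxy-1-benzofuran-5-yl]propyl acetate | O=Cc1c(-c2ccc(O)c(OC)c2)oc2c(OC)cc(CCCOC(C)=O)cc12 | intermediate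
12 | 2-(4-hydroxy-3-methoxyphenyl)-5-(3-hydroxypropyl)-7-methoxy-1-benzofuran-3-carbaldehyde | COc1cc(-c2oc3c(OC)cc(CCCO)cc3c2C=O)ccc1O | target

**Step count**

Total steps: 8. Longest linear sequence: 7 steps (steps 1, 2, 4, 5, 6, 7, 8 from compound 1); step 3 is a one-step side branch.

**Steps most likely to fail**

1. Step 5 (keto–ester McMurry coupling). The ketyl may dimerise intermolecularly to a pinacol, the ketone may simply be reduced, or the aryl ester may be cleaved reductively before ring closure. The fallback makes the same C2=C3 bond by a polar intramolecular Wittig reaction. It sets out from compound 4. NaBH4 (EtOH, 0 °C) should reduce the ketone to racemic 3-[4-hydroxy-3-(1-hydroxyethyl)-5-methoxyphenyl]propyl acetate F1. PPh3·HBr (MeCN, reflux) should convert this, through the ortho-quinone methide, into racemic {1-[5-(3-acetoxypropyl)-2-hydroxy-3-methoxyphenyl]ethyl}triphenylphosphonium bromide F2. Acid chloride 6 and Et3N in toluene at reflux should then acylate the phenol to the O-aroyl phosphonium bromide F3; its ylide closes onto the ester carbonyl with loss of triphenylphosphine oxide. The fallback comes back to the route at compound 8.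

2. Step 6 (DDQ oxidation of the 3-methyl group). Hydride abstraction may occur at the wrong benzylic site (side-chain ArCH2 or the benzyl ether), the oxidation may stop at the alcohol stage, or the electron-rich benzofuran may couple oxidatively. The fallback sets out from compound 8. Radical bromination (NBS, AIBN, PhCF3, reflux) should give 3-{2-[4-(benzyloxy)-3-methoxyphenyl]-3-(bromomethyl)-7-methoxy-1-benzofuran-5-yl}propyl acetate F4. Kornblum oxidation (DMSO, NaHCO3, 90 °C) then converts the bromide into the aldehyde, and the fallback comes back at compound 10.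

3. Step 2 (Fries rearrangement). The acyl group may be transferred to C5 (para to the methoxy group) instead of C6, the guaiacyl methyl ether may be lost, or intermolecular transacylation may give mixtures. The fallback replaces the rearrangement by halogenation and cross-coupling and sets out from compound 1. NBS (MeCN, 0 °C) should brominate ortho to the free phenol to give 2-bromo-4-(3-hydroxypropyl)-6-methoxyphenol F5. Ac2O/pyridine gives 3-(4-acetoxy-3-bromo-5-methoxyphenyl)propyl acetate F6. Stille coupling with tributyl(1-ethoxyvinyl)stannane and Pd(PPh3)4 (zerovalent palladium) in toluene at 100 °C gives the enol ether 3-[4-acetoxy-3-(1-ethoxyvinyl)-5-methoxyphenyl]propyl acetate F7. Hydrolysis (1 M HCl, THF, rt) gives 2-acetyl-4-(3-acetoxypropyl)-6-methoxyphenyl acetate F8. Selective aminolysis of the aryl acetate (pyrrolidine, CH2Cl2, 0 °C) then comes back to the route at compound 4.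

**Further compounds**

F1 | step 5 | 3-[4-hydroxy-3-(1-hydroxyethyl)-5-methoxyphenyl]propyl acetate (racemic) | CC(O)c1cc(CCCOC(C)=O)cc(OC)c1O
F2 | step 5 | {1-[5-(3-acetoxypropyl)-2-hydroxy-3-methoxyphenyl]ethyl}triphenylphosphonium bromide (racemic) | CC(c1cc(CCCOC(C)=O)cc(OC)c1O)[P+](c1ccccc1)(c1ccccc1)c1ccccc1.[Br-]
F3 | step 5 | {1-[5-(3-acetoxypropyl)-2-{[4-(benzyloxy)-3-methoxybenzoyl]oxy}-3-methoxyphenyl]ethyl}triphenylphosphonium bromide (racemic) | CC(c1cc(CCCOC(C)=O)cc(OC)c1OC(=O)c1ccc(OCc2ccccc2)c(OC)c1)[P+](c1ccccc1)(c1ccccc1)c1ccccc1.[Br-]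
F4 | step 6 | 3-{2-[4-(benzyloxy)-3-methoxyphenyl]-3-(bromomethyl)-7-methoxy-1-benzofuran-5-yl}propyl acetate | BrCc1c(-c2ccc(OCc3ccccc3)c(OC)c2)oc2c(OC)cc(CCCOC(C)=O)cc12
F5 | step 2 | 2-bromo-4-(3-hydroxypropyl)-6-methoxyphenol | COc1cc(CCCO)cc(Br)c1O
F6 | step 2 | 3-(4-acetoxy-3-bromo-5-methoxyphenyl)propyl acetate | COc1cc(CCCOC(C)=O)cc(Br)c1OC(C)=O
F7 | step 2 | 3-[4-acetoxy-3-(1-ethoxyvinyl)-5-methoxyphenyl]propyl acetate | CCOC(=C)c1cc(CCCOC(C)=O)cc(OC)c1OC(C)=O
F8 | step 2 | 2-acetyl-4-(3-acetoxypropyl)-6-methoxyphenyl acetate | CC(=O)OCCCc1cc(OC)c(OC(C)=O)c(C(C)=O)c1
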